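**Retrosynthetic overview**
1. The only ring, the 3-hydroxy-4,5-dimethoxyphenyl ring, is bought. The plan rests on the trisubstituted C2=C3 alkene of the central 2-(acyloxymethyl)but-2-enoate, whose C4 methyl lies cis to the C1 ester carbonyl (Z, the less stable arrangement).
2. Endgame disconnections: the phenol O–Si bond, then the angelate acyl–O bond at the C2–CH2O arm (angelic acid, geometry bought), then the 4-methoxybenzyl ether that masks this arm.
3. Key disconnection: C2=C3 is opened to acetaldehyde and the α-[(4-methoxybenzyloxy)methyl] bis(trifluoroethyl)phosphonoacetate of the S carbinol (Still–Gennari olefination).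
4. The phosphonate comes from C-alkylation of the phosphonoacetate ester with 4-methoxybenzyl chloromethyl ether, the ester from the S alcohol and the phosphonoacetic acid, and the S centre from catalytic enantioselective Et2Zn addition to the silylated aldehyde.
5. No ring is formed at any stage. The order of events is carbinol stereocentre, ester, C2–CH2 bond, C2=C3 bond, angelate.

Key step: step 8

Assumption: 4-methoxybenzyl chloromethyl ether does not keep and is not bought, so its two-step preparation is counted in the route. All other starting materials and reagents are taken as purchasable.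

Abbreviation: TBS = tert-butyldimethylsilyl.

**Step 1**
Reactants: 1 3-hydroxy-4,5-dimethoxybenzaldehyde
Product: 2 3-(TBSO)-4,5-dimethoxybenzaldehyde
Conditions: TBSCl, imidazole, DMF, rt
Reagents that add atoms: tert-butyldimethylsilyl chloride (TBSCl), CC(C)(C)[Si](C)(C)Cl
Why: Imidazole-promoted O-silylation of the only hydroxyl group gives an aryl silyl ether that should withstand Et2Zn, NaH, KN(SiMe3)2 and DDQ and that leaves with fluoride at the end.

**Step 2**
Reactants: 2 3-(TBSO)-4,5-dimethoxybenzaldehyde
Product: 3 (S)-1-[3-(TBSO)-4,5-dimethoxyphenyl]propan-1-ol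
Conditions: Et2Zn (2 equiv), (2S)-(−)-3-exo-(dimethylamino)isoborneol (5 mol %), toluene, 0 °C; sat. aq NH4Cl
Reagents that add atoms: diethylzinc, CC[Zn]CC
Why: This is an amino-alcohol-catalysed enantioselective addition of a dialkylzinc to an aromatic aldehyde, in which the chiral zinc aminoalkoxide directs ethyl transfer to the Si face of the formyl group (the sense known for benzaldehydes) and so sets the S carbinol centre.

**Step 3**
Reactants: 4 methyl bis(2,2,2-trifluoroethyl)phosphonoacetate
Product: 5 2-[bis(2,2,2-trifluoroethoxy)phosphoryl]acetic acid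
Conditions: LiOH (1.05 equiv), THF/H2O, 0 °C; then 1 M HCl
Reagents that add atoms: lithium hydroxide, [Li+].[OH-]
Why: In this saponification with one equivalent of hydroxide in the cold, attack at the unhindered methyl ester carbonyl should outrun attack at phosphorus, so both trifluoroethyl groups are kept.

**Step 4**
Reactants: 3 (S)-1-[3-(TBSO)-4,5-dimethoxyphenyl]propan-1-ol; 5 2-[bis(2,2,2-trifluoroethoxy)phosphoryl]acetic acid
Product: 6 (S)-1-[3-(TBSO)-4,5-dimethoxyphenyl]propyl 2-[bis(2,2,2-trifluoroethoxy)phosphoryl]acetate
Conditions: DCC, 4-(dimethylamino)pyridine (cat.), CH2Cl2, 0 °C → rt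
Reagents that add atoms: none
Why: In this Steglich esterification the small unbranched acid acylates the hindered secondary benzylic alcohol easily, and the carbinol C–O bond is never broken, so the S configuration is retained.

**Step 5**
Reactants: 7 4-methoxybenzyl alcohol
Product: 8 4-methoxybenzyl methylthiomethyl ether
Conditions: NaH, NaI, MeSCH2Cl, 1,2-dimethoxyethane, 0 °C → rt
Reagents that add atoms: chloromethyl methyl sulfide, CSCCl
Why: Williamson-type etherification of the sodium alkoxide with iodomethyl methyl sulfide, made in the flask by Finkelstein exchange, is the standard way to a methylthiomethyl ether.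

**Step 6**
Reactants: 8 4-methoxybenzyl methylthiomethyl ether
Product: 9 4-methoxybenzyl chloromethyl ether
Conditions: SO2Cl2, CH2Cl2, −78 °C; volatiles removed in vacuo, used at once
Reagents that add atoms: sulfuryl chloride, O=S(=O)(Cl)Cl
Why: In this chlorinolysis of an O,S-acetal, SO2Cl2 chlorinates sulfur and the chlorosulfonium ion breaks down to the α-chloro ether, while the low temperature spares the anisole ring and the benzylic ether.

**Step 7**
Reactants: 6 (S)-1-[3-(TBSO)-4,5-dimethoxyphenyl]propyl 2-[bis(2,2,2-trifluoroethoxy)phosphoryl]acetate; 9 4-methoxybenzyl chloromethyl ether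
Product: 11 (S)-1-[3-(TBSO)-4,5-dimethoxyphenyl]propyl 2-[bis(2,2,2-trifluoroethoxy)phosphoryl]-3-[(4-methoxybenzyl)oxy]propanoate (both epimers at C2), via sodium carbanion 10 (not isolated)
Conditions: NaH (1.0 equiv), THF, 0 °C; then 9 (1.1 equiv), −78 → 0 °C
Reagents that add atoms: sodium hydride, [Na+].[H-] (sodium is held only in intermediate 10)
Why: C-alkylation of a stabilised phosphonoacetate carbanion with a very reactive α-chloro ether is known for benzyl chloromethyl ether with malonates and phosphonoacetates; the product is a weaker C–H acid than 6, which holds back a second alkylation, and the new C2 centre forms without control because the next step erases it.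

**Step 8**
Reactants: 11 (S)-1-[3-(TBSO)-4,5-dimethoxyphenyl]propyl 2-[bis(2,2,2-trifluoroethoxy)phosphoryl]-3-[(4-methoxybenzyl)oxy]propanoate; 12 acetaldehyde
Product: 14 (S)-1-[3-(TBSO)-4,5-dimethoxyphenyl]propyl (Z)-2-{[(4-methoxybenzyl)oxy]methyl}but-2-enoate, via potassium carbanion 13 (not isolated)
Conditions: KN(SiMe3)2 (1.0 equiv), 18-crown-6 (3 equiv), THF, −78 °C; then 12 (5 equiv, freshly distilled), −78 °C; sat. aq NH4Cl at −78 °C
Reagents that add atoms: potassium bis(trimethylsilyl)amide, [K+].C[Si](C)(C)[N-][Si](C)(C)C (potassium is held only in intermediate 13)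
Why: KN(SiMe3)2 removes the one C2–H of either epimer of 11 and gives a single planar carbanion 13, freed from its potassium ion by 18-crown-6, which adds to the formyl carbon of 12; the alkoxide adduct closes on phosphorus and breaks up by syn cycloreversion into the C2=C3 double bond and the phosphate diester salt. The closest known reaction type is the Still–Gennari variant of the Horner–Wadsworth–Emmons olefination with α-alkyl bis(trifluoroethyl)phosphonoacetates, which turns the phosphonopropionate and acetaldehyde into angelates, and ordinary α-(alkoxymethyl)phosphonoacetates are known olefination partners as well. No ring is closed in the product (the four-membered P–O species is only a fleeting stage of the elimination) and no stereocentre is made: the C2 centre of 11 is erased and the S carbinol carbon, which bears no acidic hydrogen, is not touched. The first selectivity needed is Z over E: the electron-poor trifluoroethoxy groups make phosphorus so electrophilic that the kinetically preferred adduct eliminates faster than it reverts, and this adduct places the C4 methyl cis to the ester carbonyl. The second is olefination over E1cB loss of the β-oxygen substituent: 4-methoxybenzyl oxide is a poor leaving group from a carbanion stabilised by both the ester and the phosphoryl group, and since alkoxides add readily to 2-phosphonoacrylates the elimination is also uphill, so at −78 °C capture by the unhindered aldehyde should win. Adding an excess of 12 to the preformed carbanion, with no base left over, limits aldol self-condensation, and any E isomer should be removable by chromatography at 14 or 15.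

**Step 9**
Reactants: 14 (S)-1-[3-(TBSO)-4,5-dimethoxyphenyl]propyl (Z)-2-{[(4-methoxybenzyl)oxy]methyl}but-2-enoate
Product: 15 (S)-1-[3-(TBSO)-4,5-dimethoxyphenyl]propyl (Z)-2-(hydroxymethyl)but-2-enoate
Conditions: DDQ (1.2 equiv), CH2Cl2/pH 7 phosphate buffer (10:1), 0 °C
Reagents that add atoms: none
Why: Oxidative cleavage of a 4-methoxybenzyl ether with DDQ proceeds by hydride abstraction at the ether CH2 and hydrolysis of the oxocarbenium ion; the other benzylic C–H bears a deactivating acyloxy group and has its para-methoxy group twisted out of conjugation by two ortho substituents, so it should react far more slowly, and the buffer keeps acid away from the benzylic ester.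

**Step 10**
Reactants: 15 (S)-1-[3-(TBSO)-4,5-dimethoxyphenyl]propyl (Z)-2-(hydroxymethyl)but-2-enoate; 16 angelic acid [(Z)-2-methylbut-2-enoic acid]
Product: 18 (S)-1-[3-(TBSO)-4,5-dimethoxyphenyl]propyl (Z)-2-({[(Z)-2-methylbut-2-enoyl]oxy}methyl)but-2-enoate, via mixed anhydride 17 (not isolated)
Conditions: 16, 2,4,6-Cl3C6H2COCl, Et3N (1.5 equiv each), toluene, rt; then 15, solid NaHCO3, 70 °C, no nucleophilic catalyst
Reagents that add atoms: 2,4,6-trichlorobenzoyl chloride, O=C(Cl)c1c(Cl)cc(Cl)cc1Cl (its aroyl group is held only in intermediate 17)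
Why: In this Yamaguchi-type esterification the unhindered primary alcohol attacks the less shielded angeloyl carbonyl of 17, leaving out the pyridine catalyst closes the conjugate addition–elimination path from angelate to tiglate, and the insoluble NaHCO3 takes up the strong acid before it can ionise the benzylic ester.

**Step 11**
Reactants: 18 (S)-1-[3-(TBSO)-4,5-dimethoxyphenyl]propyl (Z)-2-({[(Z)-2-methylbut-2-enoyl]oxy}methyl)but-2-enoate
Product: 19 (S)-1-(3-hydroxy-4,5-dimethoxyphenyl)propyl (Z)-2-({[(Z)-2-methylbut-2-enoyl]oxy}methyl)but-2-enoate (CNP0282120.1)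
Conditions: Bu4NF/AcOH (1:1), THF, 0 °C
Reagents that add atoms: none
Why: Fluoride cleaves the aryl silyl ether, the most fluoride-labile kind of silyl ether, and acetic acid protonates the phenoxide at once so that ester exchange, alkene isomerisation and displacement of the allylic angelate are avoided; the phenol is meta to the benzylic carbon, so no quinone methide can form.

**Compound list**
1 | 3-hydroxy-4,5-dimethoxybenzaldehyde | O=Cc1cc(O)c(OC)c(OC)c1 | starting material
2 | 3-(TBSO)-4,5-dimethoxybenzaldehyde | O=Cc1cc(O[Si](C)(C)C(C)(C)C)c(OC)c(OC)c1 | intermediate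
3 | (S)-1-[3-(TBSO)-4,5-dimethoxyphenyl]propan-1-ol | O[C@@H](CC)c1cc(O[Si](C)(C)C(C)(C)C)c(OC)c(OC)c1 | intermediate
4 | methyl bis(2,2,2-trifluoroethyl)phosphonoacetate | COC(=O)CP(=O)(OCC(F)(F)F)OCC(F)(F)F | starting material
5 | 2-[bis(2,2,2-trifluoroethoxy)phosphoryl]acetic acid | OC(=O)CP(=O)(OCC(F)(F)F)OCC(F)(F)F | intermediate
6 | (S)-1-[3-(TBSO)-4,5-dimethoxyphenyl]propyl 2-[bis(2,2,2-trifluoroethoxy)phosphoryl]acetate | O=C(CP(=O)(OCC(F)(F)F)OCC(F)(F)F)O[C@@H](CC)c1cc(O[Si](C)(C)C(C)(C)C)c(OC)c(OC)c1 | intermediate
7 | 4-methoxybenzyl alcohol | COc1ccc(CO)cc1 | starting material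
8 | 4-methoxybenzyl methylthiomethyl ether | COc1ccc(COCSC)cc1 | intermediate
9 | 4-methoxybenzyl chloromethyl ether | COc1ccc(COCCl)cc1 | intermediate
10 | sodium carbanion of 6 (not isolated) | [Na+].O=C([CH-]P(=O)(OCC(F)(F)F)OCC(F)(F)F)O[C@@H](CC)c1cc(O[Si](C)(C)C(C)(C)C)c(OC)c(OC)c1 | intermediate
11 | (S)-1-[3-(TBSO)-4,5-dimethoxyphenyl]propyl 2-[bis(2,2,2-trifluoroethoxy)phosphoryl]-3-[(4-methoxybenzyl)oxy]propanoate, both epimers at C2 | COc1ccc(COCC(C(=O)O[C@@H](CC)c2cc(O[Si](C)(C)C(C)(C)C)c(OC)c(OC)c2)P(=O)(OCC(F)(F)F)OCC(F)(F)F)cc1 | intermediate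
12 | acetaldehyde | CC=O | starting material
13 | potassium carbanion of 11 (not isolated) | [K+].COc1ccc(COC[C-](C(=O)O[C@@H](CC)c2cc(O[Si](C)(C)C(C)(C)C)c(OC)c(OC)c2)P(=O)(OCC(F)(F)F)OCC(F)(F)F)cc1 | intermediate
14 | (S)-1-[3-(TBSO)-4,5-dimethoxyphenyl]propyl (Z)-2-{[(4-methoxybenzyl)oxy]methyl}but-2-enoate | C/C=C(/COCc1ccc(OC)cc1)C(=O)O[C@@H](CC)c1cc(O[Si](C)(C)C(C)(C)C)c(OC)c(OC)c1 | intermediate
15 | (S)-1-[3-(TBSO)-4,5-dimethoxyphenyl]propyl (Z)-2-(hydroxymethyl)but-2-enoate | C/C=C(/CO)C(=O)O[C@@H](CC)c1cc(O[Si](C)(C)C(C)(C)C)c(OC)c(OC)c1 | intermediate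
16 | angelic acid, (Z)-2-methylbut-2-enoic acid | C/C=C(/C)C(=O)O | starting material
17 | (Z)-2-methylbut-2-enoic 2,4,6-trichlorobenzoic anhydride (not isolated) | C/C=C(/C)C(=O)OC(=O)c1c(Cl)cc(Cl)cc1Cl | intermediate
18 | (S)-1-[3-(TBSO)-4,5-dimethoxyphenyl]propyl (Z)-2-({[(Z)-2-methylbut-2-enoyl]oxy}methyl)but-2-enoate | C/C=C(/C)C(=O)OC/C(=C/C)C(=O)O[C@@H](CC)c1cc(O[Si](C)(C)C(C)(C)C)c(OC)c(OC)c1 | intermediate
19 | (S)-1-(3-hydroxy-4,5-dimethoxyphenyl)propyl (Z)-2-({[(Z)-2-methylbut-2-enoyl]oxy}methyl)but-2-enoate, CNP0282120.1 | C/C=C(/C)C(=O)OC/C(=C/C)C(=O)O[C@@H](CC)c1cc(O)c(OC)c(OC)c1 | target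

**Total step count:** 11
**Longest linear sequence:** 8 steps (steps 1, 2, 4, 7, 8, 9, 10, 11; 1 → 2 → 3 → 6 → 11 → 14 → 15 → 18 → 19). Steps 3 and 5–6 are side branches that join at steps 4 and 7.

**Steps most likely to fail**

**Step 8.**
- Risk: the carbanion may shed 4-methoxybenzyl oxide (E1cB) before it meets the aldehyde. The bulk of the α-arm and of the ester may erode the Z selectivity. Acetaldehyde may be lost to enolisation and aldol self-condensation.
- Fallback, from 3 back to 14: the geometry is taken from a vinyl iodide instead of from an olefination. Crotonaldehyde is α-iodinated (I2, K2CO3, cat. 4-(dimethylamino)pyridine, THF/H2O) to (Z)-2-iodobut-2-enal F1. This is reduced (NaBH4, MeOH, 0 °C) to (Z)-2-iodobut-2-en-1-ol F2 and etherified (4-methoxybenzyl trichloroacetimidate, cat. camphorsulfonic acid, CH2Cl2) to (Z)-2-iodobut-2-enyl 4-methoxybenzyl ether F3, in which the methyl group already stands cis to iodine. Palladium-catalysed alkoxycarbonylation of F3 with alcohol 3 as the nucleophile (PdCl2(PPh3)2, CO 1 atm, Et3N, DMF, 60 °C) replaces iodine by the ester carbonyl with retention of the alkene geometry and gives 14.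

**Step 7.**
- Risk: the chloro ether may decompose before it is consumed, and the ambident carbanion may be alkylated twice or on oxygen.
- Fallback, from 6 (through 10) back to 13: the C2–CH2 bond is made by a Mannich reaction and the CH2–O bond by conjugate addition. Carbanion 10 is trapped with dimethyl(methylidene)ammonium iodide (Eschenmoser's salt, THF, 0 °C) to give the 3-(dimethylamino)propanoate F4. MeI turns it into the trimethylammonium iodide F5, which loses trimethylamine on stirring with aqueous NaHCO3/CH2Cl2 and gives the 2-phosphonoacrylate F6. Alcohol 7 is deprotonated (KN(SiMe3)2, 18-crown-6, THF, −78 °C) to potassium 4-methoxybenzyl oxide F7. Its oxa-Michael addition to the terminal CH2 of F6 gives carbanion 13 directly, ready for acetaldehyde in the same flask.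

**Step 10.**
- Risk: activation of the angeloyl carbonyl may let the Z alkene of the acyl group isomerise to the E geometry or slip out of conjugation, and long heating may harm the benzylic ester.
- Fallback, from 15 and 16 back to 18: the alcohol is activated in place of the acid. A Mitsunobu reaction (PPh3, diisopropyl azodicarboxylate, toluene, 0 °C) turns the primary allylic hydroxyl into an oxyphosphonium leaving group that the angelate anion displaces at CH2 (SN2). The angeloyl carbonyl is therefore never made electrophilic. No compound outside the compound list is made (F0).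

**Further compounds**
F1 | step 8 | (Z)-2-iodobut-2-enal | C/C=C(\I)C=O
F2 | step 8 | (Z)-2-iodobut-2-en-1-ol | C/C=C(\I)CO
F3 | step 8 | (Z)-2-iodobut-2-enyl 4-methoxybenzyl ether | C/C=C(\I)COCc1ccc(OC)cc1
F4 | step 7 | (S)-1-[3-(TBSO)-4,5-dimethoxyphenyl]propyl 2-[bis(2,2,2-trifluoroethoxy)phosphoryl]-3-(dimethylamino)propanoate, both epimers at C2 | CN(C)CC(C(=O)O[C@@H](CC)c1cc(O[Si](C)(C)C(C)(C)C)c(OC)c(OC)c1)P(=O)(OCC(F)(F)F)OCC(F)(F)F
F5 | step 7 | trimethylammonium iodide of F4 | [I-].C[N+](C)(C)CC(C(=O)O[C@@H](CC)c1cc(O[Si](C)(C)C(C)(C)C)c(OC)c(OC)c1)P(=O)(OCC(F)(F)F)OCC(F)(F)F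
F6 | step 7 | (S)-1-[3-(TBSO)-4,5-dimethoxyphenyl]propyl 2-[bis(2,2,2-trifluoroethoxy)phosphoryl]prop-2-enoate | C=C(C(=O)O[C@@H](CC)c1cc(O[Si](C)(C)C(C)(C)C)c(OC)c(OC)c1)P(=O)(OCC(F)(F)F)OCC(F)(F)F
F7 | step 7 | potassium 4-methoxybenzyl oxide | [K+].[O-]Cc1ccc(OC)cc1
F0 | step 10 | none | none
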